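**Retrosynthetic overview**
- The target comes from its C2-hydroxy (lactol), 8-O-MOM precursor by ionic hydrogenation of the lactol C–OH and loss of MOM; the pyran ring is never opened.
- That quinonyl lactol comes from forming the C3–C(ring B) bond: enantioselective amine-catalysed α-arylation of a chroman-2-ol (a masked 3-arylpropanal) with 2,3-dimethoxy-1,4-benzoquinone, then hydroquinone → quinone oxidation. This key step sets C3 and delivers ring B at the quinone oxidation level.
- The chroman-2-ol comes from a dihydrocoumarin, and that from the coumarin fraxetin (7-O-methylation, 8-O-MOM, C3=C4 hydrogenation, half-reduction of the lactone).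
- The quinone comes from 2,3-dimethoxyphenol by para-oxidation.
- Ring order: rings A and C are bought together as the coumarin, ring B is made as the quinone, and no ring is closed late. The usual isoflavone or auxiliary-alkylation/Mitsunobu logic is not used.

Assumption: the diarylprolinol silyl ether shields the enamine face in the usual way, so the (R)-catalyst is specified for the (3S) product; its enantiomer is equally available if the sense proves opposite.

**Step 1**
Reactants: 1 fraxetin (7,8-dihydroxy-6-methoxy-2H-chromen-2-one)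
Product: 2 fraxidin (8-hydroxy-6,7-dimethoxy-2H-chromen-2-one)
Conditions: MeI (1.05 equiv), Li2CO3 (1.1 equiv), DMF, 40 °C
Reagents that add atoms: iodomethane, CI
Why: Regioselective Williamson O-methylation, because the 7-OH is para to C4a and therefore a vinylogous carboxylic acid, so the weak base forms mainly the 7-phenoxide, which is the one alkylated.

**Step 2**
Reactants: 2 fraxidin
Product: 3 6,7-dimethoxy-8-(methoxymethoxy)-2H-chromen-2-one
Conditions: MOMCl (1.5 equiv), iPr2NEt (2 equiv), CH2Cl2, 0 °C → rt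
Reagents that add atoms: chloromethyl methyl ether, COCCl
Why: O-alkylation of the remaining phenol with an α-chloro ether (MOM protection) gives an acetal that survives hydrogenation, hydride, amine catalysis and Ag2O but is cleaved by acid in the last step.

**Step 3**
Reactants: 3 6,7-dimethoxy-8-(methoxymethoxy)-2H-chromen-2-one
Product: 4 6,7-dimethoxy-8-(methoxymethoxy)-3,4-dihydro-2H-chromen-2-one
Conditions: H2 (3 atm), 10% Pd/C, EtOAc, rt
Reagents that add atoms: none
Why: Heterogeneous catalytic hydrogenation saturates the conjugated C3=C4 bond of the coumarin while aryl ethers, the MOM acetal and the lactone are inert in neutral EtOAc.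

**Step 4**
Reactants: 4 6,7-dimethoxy-8-(methoxymethoxy)-3,4-dihydro-2H-chromen-2-one
Product: 5 6,7-dimethoxy-8-(methoxymethoxy)-3,4-dihydro-2H-chromen-2-ol
Conditions: iBu2AlH (1.1 equiv), CH2Cl2, –78 °C; aq. KNaC4H4O6
Reagents that add atoms: none
Why: Partial reduction of the aryl lactone with iBu2AlH stops at the tetrahedral aluminate at –78 °C and gives the lactol (a ring-closed 3-arylpropanal) on work-up.

**Step 5**
Reactants: 6 2,3-dimethoxyphenol
Product: 7 2,3-dimethoxy-1,4-benzoquinone
Conditions: (KSO3)2NO (2.2 equiv), KH2PO4, H2O/acetone, 0 °C → rt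
Reagents that add atoms: potassium nitrosodisulfonate, [K+].[K+].[O]N(S(=O)(=O)[O-])S(=O)(=O)[O-]
Why: Teuber oxidation, in which the nitroxyl radical dehydrogenates the phenol and oxygenates its free para position to give the p-quinone.

**Step 6**
Reactants: 5 6,7-dimethoxy-8-(methoxymethoxy)-3,4-dihydro-2H-chromen-2-ol; 7 2,3-dimethoxy-1,4-benzoquinone (1.2 equiv)
Product: 9 5-[(3S)-2-hydroxy-6,7-dimethoxy-8-(methoxymethoxy)-3,4-dihydro-2H-chromen-3-yl]-2,3-dimethoxycyclohexa-2,5-diene-1,4-dione, via hydroquinone lactol 8 (not isolated)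
Conditions: (R)-2-{bis[3,5-bis(trifluoromethyl)phenyl](trimethylsilyloxy)methyl}pyrrolidine (15 mol%), EtOH/H2O 9:1, 4 °C → rt; extractive work-up; then Ag2O (2 equiv), Na2SO4, Et2O, 0 °C → rt
Reagents that add atoms: water, O
Why: Proposed new method: the closest known reaction type is the diarylprolinol silyl ether catalysed enamine α-arylation of aldehydes with 1,4-quinones, here extended to a lactol donor and a 2,3-dialkoxyquinone; 5 opens to its aldehyde, the E-enamine adds to the only free (C5/C6, equivalent) position of symmetrical 7 from the face opposite the CAr2(OSiMe3) group of the (R)-catalyst, which sets C3 as S, tautomerization gives hydroquinone 8, which is held as a configurationally stable lactol, and Ag2O then dehydrogenates only the hydroquinone so that the chroman-2-ol is the sole lactol left.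

**Step 7**
Reactants: 9 5-[(3S)-2-hydroxy-6,7-dimethoxy-8-(methoxymethoxy)-3,4-dihydro-2H-chromen-3-yl]-2,3-dimethoxycyclohexa-2,5-diene-1,4-dione
Product: 11 5-[(3S)-8-hydroxy-6,7-dimethoxy-3,4-dihydro-2H-chromen-3-yl]-2,3-dimethoxycyclohexa-2,5-diene-1,4-dione, via MOM-protected chroman quinone 10 (not isolated)
Conditions: Et3SiH (6 equiv), CF3CO2H (20 equiv), CH2Cl2, –40 °C → rt
Reagents that add atoms: none
Why: Kursanov–Parnes ionic hydrogenation, in which acid ionizes the lactol to the aryloxy-stabilized oxocarbenium ion that excess Et3SiH traps at low temperature before the C3 proton can be lost (C3 stays S, no new stereocenter), the quinone tolerating Et3SiH/CF3CO2H as in reductions of quinone-fused lactols, while on warming the same acid cleaves the MOM acetal and the silane scavenges the methoxymethyl cation.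

**Compound list**
1 | fraxetin (7,8-dihydroxy-6-methoxy-2H-chromen-2-one) | O=C1C=Cc2cc(OC)c(O)c(O)c2O1 | starting material
2 | fraxidin (8-hydroxy-6,7-dimethoxy-2H-chromen-2-one) | O=C1C=Cc2cc(OC)c(OC)c(O)c2O1 | intermediate
3 | 6,7-dimethoxy-8-(methoxymethoxy)-2H-chromen-2-one | O=C1C=Cc2cc(OC)c(OC)c(OCOC)c2O1 | intermediate
4 | 6,7-dimethoxy-8-(methoxymethoxy)-3,4-dihydro-2H-chromen-2-one | O=C1CCc2cc(OC)c(OC)c(OCOC)c2O1 | intermediate
5 | 6,7-dimethoxy-8-(methoxymethoxy)-3,4-dihydro-2H-chromen-2-ol (racemic at C2; ring-chain tautomer of the 3-arylpropanal) | OC1CCc2cc(OC)c(OC)c(OCOC)c2O1 | intermediate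
6 | 2,3-dimethoxyphenol | COc1cccc(O)c1OC | starting material
7 | 2,3-dimethoxy-1,4-benzoquinone | COC1=C(OC)C(=O)C=CC1=O | intermediate
8 | (3S)-3-(2,5-dihydroxy-3,4-dimethoxyphenyl)-6,7-dimethoxy-8-(methoxymethoxy)-3,4-dihydro-2H-chromen-2-ol (C2 epimers; equilibrates with its 2,3-dihydrobenzofuran-2-ol ring isomer) | COc1c(OC)c(O)c([C@H]2C(O)Oc3c(cc(OC)c(OC)c3OCOC)C2)cc1O | intermediate
9 | 5-[(3S)-2-hydroxy-6,7-dimethoxy-8-(methoxymethoxy)-3,4-dihydro-2H-chromen-3-yl]-2,3-dimethoxycyclohexa-2,5-diene-1,4-dione (C2 epimers) | COC1=C(OC)C(=O)C([C@H]2C(O)Oc3c(cc(OC)c(OC)c3OCOC)C2)=CC1=O | intermediate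
10 | 5-[(3S)-6,7-dimethoxy-8-(methoxymethoxy)-3,4-dihydro-2H-chromen-3-yl]-2,3-dimethoxycyclohexa-2,5-diene-1,4-dione | COC1=C(OC)C(=O)C([C@H]2COc3c(cc(OC)c(OC)c3OCOC)C2)=CC1=O | intermediate
11 | 5-[(3S)-8-hydroxy-6,7-dimethoxy-3,4-dihydro-2H-chromen-3-yl]-2,3-dimethoxycyclohexa-2,5-diene-1,4-dione | COC1=C(OC)C(=O)C([C@H]2COc3c(cc(OC)c(OC)c3O)C2)=CC1=O | target

**Totals**
Total step count: 7. Longest linear sequence: 6 steps (1 → 2 → 3 → 4 → 5 → 9 → 11); step 5 is a one-step side branch.

**Three steps most likely to fail**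

Step 6 (key arylation). The dimethoxyquinone is a weaker Michael acceptor than the quinones for which this reaction type is established. The aldehyde is present only as a small equilibrium fraction of the lactol. The product, once oxidized, could accept a second enamine, and the ee must survive the oxidation.

The fallback sets out from 7 and 5 and comes back at 11. It brings ring B in as a protected hydroquinone by copper/amine dual-catalytic α-arylation with a diaryliodonium salt instead of Michael addition to the quinone. 7 is reduced (Na2S2O4, EtOAc/H2O) to 2,3-dimethoxybenzene-1,4-diol F1 and benzylated (BnBr, K2CO3, DMF) to 1,4-bis(benzyloxy)-2,3-dimethoxybenzene F2. MesI(OAc)2 and TfOH (CH2Cl2, –40 °C) convert F2 into [2,5-bis(benzyloxy)-3,4-dimethoxyphenyl](2,4,6-trimethylphenyl)iodonium trifluoromethanesulfonate F3. 5 and F3 are then combined with CuBr (10 mol%), NaHCO3 and the trifluoroacetate salt of 5-benzyl-2-tert-butyl-3-methylimidazolidin-4-one (20 mol%, the enantiomer that gives 3S) in toluene/Et2O. This gives (3S)-3-[2,5-bis(benzyloxy)-3,4-dimethoxyphenyl]-6,7-dimethoxy-8-(methoxymethoxy)-3,4-dihydro-2H-chromen-2-ol F4, in which the ring B oxygens are blocked so only the chroman lactol can exist. Et3SiH/CF3CO2H reduces the lactol and removes the MOM group to give (3S)-3-[2,5-bis(benzyloxy)-3,4-dimethoxyphenyl]-6,7-dimethoxy-3,4-dihydro-2H-chromen-8-ol F5. Hydrogenolysis (H2, Pd/C, EtOAc) gives (3S)-3-(2,5-dihydroxy-3,4-dimethoxyphenyl)-6,7-dimethoxy-3,4-dihydro-2H-chromen-8-ol F6, and Ag2O (Et2O, 0 °C) oxidizes this hydroquinone to 11.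

Step 7 (lactol reduction). The oxocarbenium ion at C2 can lose the C3 proton, which is also vinylogously activated by the quinone, to give an achiral 4H-chromene and erase the stereocenter. The medium may also partly reduce the quinone, which is harmless because brief Ag2O or air treatment restores it.

The fallback sets out from 8 and comes back at 10, and never places a cation next to C3. 8 is not oxidized but reduced in the same flask (NaBH4, EtOH, 0 °C), which opens either lactol form to (2S)-2-(2,5-dihydroxy-3,4-dimethoxyphenyl)-3-[2-hydroxy-4,5-dimethoxy-3-(methoxymethoxy)phenyl]propan-1-ol F7. Ag2O oxidizes only the hydroquinone to 5-{(2S)-1-hydroxy-3-[2-hydroxy-4,5-dimethoxy-3-(methoxymethoxy)phenyl]propan-2-yl}-2,3-dimethoxycyclohexa-2,5-diene-1,4-dione F8, in which the ring A phenol is the only phenol left. F8 is added to the pre-formed PPh3/DIAD betaine (THF, 0 °C) so that no free phosphine meets the quinone. Intramolecular Mitsunobu etherification at the primary carbon closes ring C to give 10, and CF3CO2H/CH2Cl2 then removes the MOM group as in step 7 to give 11.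

Step 1 (selective methylation). Both phenols are flanked by two ortho substituents and the selectivity rests only on the acidity difference, so 8-O-methylation or double methylation may cost material.

The fallback sets out from 6 and comes back at 3, building the coumarin de novo so that the regiochemistry is fixed by directed metalation. 6 is protected (MOMCl, iPr2NEt, CH2Cl2) as 1,2-dimethoxy-3-(methoxymethoxy)benzene F9. MOM-directed ortho-lithiation (n-BuLi, THF, 0 °C), then B(OMe)3 and H2O2/NaOH, gives 3,4-dimethoxy-2-(methoxymethoxy)phenol F10. Magnesium-mediated ortho-formylation (MgCl2, Et3N, paraformaldehyde, MeCN, reflux) gives 2-hydroxy-4,5-dimethoxy-3-(methoxymethoxy)benzaldehyde F11. Wittig olefination with Ph3P=CHCO2Et in N,N-diethylaniline at reflux gives, after thermal E/Z isomerization, ethyl (Z)-3-[2-hydroxy-4,5-dimethoxy-3-(methoxymethoxy)phenyl]prop-2-enoate F12, which lactonizes in the same flask to 3.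

**Further compounds**
F1 | step 6 | 2,3-dimethoxybenzene-1,4-diol | COc1c(O)ccc(O)c1OC
F2 | step 6 | 1,4-bis(benzyloxy)-2,3-dimethoxybenzene | COc1c(OCc2ccccc2)ccc(OCc2ccccc2)c1OC
F3 | step 6 | [2,5-bis(benzyloxy)-3,4-dimethoxyphenyl](2,4,6-trimethylphenyl)iodonium trifluoromethanesulfonate | COc1c(OCc2ccccc2)cc([I+]c2c(C)cc(C)cc2C)c(OCc2ccccc2)c1OC.[O-]S(=O)(=O)C(F)(F)F
F4 | step 6 | (3S)-3-[2,5-bis(benzyloxy)-3,4-dimethoxyphenyl]-6,7-dimethoxy-8-(methoxymethoxy)-3,4-dihydro-2H-chromen-2-ol | COc1c(OC)c(OCc2ccccc2)c([C@H]2C(O)Oc3c(cc(OC)c(OC)c3OCOC)C2)cc1OCc1ccccc1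
F5 | step 6 | (3S)-3-[2,5-bis(benzyloxy)-3,4-dimethoxyphenyl]-6,7-dimethoxy-3,4-dihydro-2H-chromen-8-ol | COc1c(OC)c(OCc2ccccc2)c([C@H]2COc3c(cc(OC)c(OC)c3O)C2)cc1OCc1ccccc1
F6 | step 6 | (3S)-3-(2,5-dihydroxy-3,4-dimethoxyphenyl)-6,7-dimethoxy-3,4-dihydro-2H-chromen-8-ol | COc1c(OC)c(O)c([C@H]2COc3c(cc(OC)c(OC)c3O)C2)cc1O
F7 | step 7 | (2S)-2-(2,5-dihydroxy-3,4-dimethoxyphenyl)-3-[2-hydroxy-4,5-dimethoxy-3-(methoxymethoxy)phenyl]propan-1-ol | COc1c(OC)c(O)c([C@@H](CO)Cc2cc(OC)c(OC)c(OCOC)c2O)cc1O
F8 | step 7 | 5-{(2S)-1-hydroxy-3-[2-hydroxy-4,5-dimethoxy-3-(methoxymethoxy)phenyl]propan-2-yl}-2,3-dimethoxycyclohexa-2,5-diene-1,4-dione | COC1=C(OC)C(=O)C([C@@H](CO)Cc2cc(OC)c(OC)c(OCOC)c2O)=CC1=O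
F9 | step 1 | 1,2-dimethoxy-3-(methoxymethoxy)benzene | COCOc1cccc(OC)c1OC
F10 | step 1 | 3,4-dimethoxy-2-(methoxymethoxy)phenol | COCOc1c(O)ccc(OC)c1OC
F11 | step 1 | 2-hydroxy-4,5-dimethoxy-3-(methoxymethoxy)benzaldehyde | COCOc1c(O)c(C=O)cc(OC)c1OC
F12 | step 1 | ethyl (Z)-3-[2-hydroxy-4,5-dimethoxy-3-(methoxymethoxy)phenyl]prop-2-enoate | CCOC(=O)/C=C\c1cc(OC)c(OC)c(OCOC)c1O
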